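**Retrosynthetic overview**

1. Target 27 ⇐ 26 by global O‑deallylation; 26 ⇐ 24 by reductive removal of a temporary phenylsulfonyl group at C5 and base equilibration of C5.
2. Cyclohexene (C1 flavonyl‑bearing, C2=C3(Me), C4H2, C5 aroyl, C6 aryl) ⇐ aldehyde 15 + sulfonyl chalcone 18 + phosphonium salt 21 in one pot: C1–C6 by amine‑catalysed Michael addition, C4–C5 by Michael addition to the α‑methylvinylphosphonium salt, C2=C3 by intramolecular Wittig reaction.
3. Enabling feature: C2 is an sp2 CH next to C1 (so C2 can be a formyl carbon and C1 its α‑carbon); C6 is β and C5 α to the aryl ketone (Michael position and sulfonyl‑stabilised carbanion); the C1/C5/C6 substituents are all‑trans (all‑equatorial). The aroyl group is 1,3 to both the C1 aryl and the C3 methyl group, a pattern a diene/chalcone Diels–Alder reaction does not deliver but this polar sequence gives exclusively.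
4. 15 ⇐ 8‑iodoflavone 11 (Suzuki vinyl ether, hydrolysis); 11 ⇐ acetophenone 4 + acid chloride 8 (C‑acylation, C‑prenylation, cyclodehydration); 18 ⇐ 8 + methyl phenyl sulfone + aldehyde 6.
5. Ring order: benzene rings bought; chromone pyranone ring in step 9; cyclohexene last, in step 15.

Key step: step 15

Remark (assumption): the sense of induction in step 15 is taken from the established behaviour of diarylprolinol silyl ethers with aldehydes and β‑aryl nitroalkenes, where the (S)‑catalyst gives (2R,3S)‑syn adducts. Mapped onto 15/18 this calls for the (R)‑catalyst; the (S)‑catalyst would be used if the mapping proved reversed.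
Remark: allyl = prop‑2‑en‑1‑yl; MOM = methoxymethyl; prenyl = 3‑methylbut‑2‑en‑1‑yl; "flavonyl" in 22–24 = 5,7‑bis(allyloxy)‑2‑[2,4‑bis(allyloxy)phenyl]‑4‑oxo‑3‑prenyl‑4H‑chromen‑8‑yl.

**Route**

Step 1
Reactants: 1 2,4,6‑trihydroxyacetophenone
Product: 2 1‑[2,6‑dihydroxy‑4‑(methoxymethoxy)phenyl]ethan‑1‑one
Conditions: MOMCl (1.05 equiv), i‑Pr2NEt, CH2Cl2, 0 °C
Reagents that add atoms: chloromethyl methyl ether, COCCl
Why: The 4‑OH is the only hydroxyl not hydrogen‑bonded to the acetyl group and the most acidic, so it should be etherified first (selective O‑alkylation, Williamson type).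

Step 2
Reactants: 2 1‑[2,6‑dihydroxy‑4‑(methoxymethoxy)phenyl]ethan‑1‑one
Product: 3 1‑[2‑hydroxy‑4‑(methoxymethoxy)‑6‑(allyloxy)phenyl]ethan‑1‑one
Conditions: allyl bromide (1.1 equiv), K2CO3, acetone, reflux
Reagents that add atoms: allyl bromide, C=CCBr
Why: After one of the two equivalent ortho hydroxyls is alkylated the other is locked in a hydrogen bond to the carbonyl and should not react under carbonate conditions (Williamson ether synthesis).

Step 3
Reactants: 3 1‑[2‑hydroxy‑4‑(methoxymethoxy)‑6‑(allyloxy)phenyl]ethan‑1‑one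
Product: 4 1‑[2‑hydroxy‑3‑iodo‑4‑(methoxymethoxy)‑6‑(allyloxy)phenyl]ethan‑1‑one
Conditions: NIS (1.05 equiv), DMF, 0 °C → rt, dark
Reagents that add atoms: N‑iodosuccinimide, O=C1CCC(=O)N1I
Why: Electrophilic aromatic iodination of 2‑hydroxy‑4,6‑dialkoxyacetophenones should go to C3, ortho to the free chelated hydroxyl, and the electron‑rich arene should react far faster than the allyl double bond.

Step 4
Reactants: 5 2,4‑dihydroxybenzaldehyde
Product: 6 2,4‑bis(allyloxy)benzaldehyde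
Conditions: allyl bromide (2.5 equiv), K2CO3, DMF, 60 °C
Reagents that add atoms: allyl bromide, C=CCBr
Why: Double Williamson etherification; the chelated 2‑OH needs the warm polar conditions.

Step 5
Reactants: 6 2,4‑bis(allyloxy)benzaldehyde
Product: 7 2,4‑bis(allyloxy)benzoic acid
Conditions: NaClO2, NaH2PO4, 2‑methyl‑2‑butene (excess), t‑BuOH–H2O, rt
Reagents that add atoms: sodium chlorite, [Na+].[O-]Cl=O
Why: Pinnick oxidation of the aldehyde; the excess trisubstituted alkene scavenges HOCl so the allyl ethers should not be chlorinated.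

Step 6
Reactants: 7 2,4‑bis(allyloxy)benzoic acid
Product: 8 2,4‑bis(allyloxy)benzoyl chloride
Conditions: (COCl)2, cat. DMF, CH2Cl2, 0 °C → rt
Reagents that add atoms: oxalyl chloride, O=C(Cl)C(Cl)=O
Why: Standard acid chloride formation through the Vilsmeier‑type chloroiminium intermediate.

Step 7
Reactants: 4 1‑[2‑hydroxy‑3‑iodo‑4‑(methoxymethoxy)‑6‑(allyloxy)phenyl]ethan‑1‑one; 8 2,4‑bis(allyloxy)benzoyl chloride
Product: 9 1‑[2‑hydroxy‑3‑iodo‑4‑(methoxymethoxy)‑6‑(allyloxy)phenyl]‑3‑[2,4‑bis(allyloxy)phenyl]propane‑1,3‑dione (largely enol)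
Conditions: LiHMDS (3.2 equiv), THF, −78 → −20 °C; then 8, −78 °C → rt; aq. NH4Cl
Reagents that add atoms: none
Why: The lithium phenoxide/enolate dianion of an o‑hydroxyacetophenone is acylated on carbon by an aroyl chloride (Claisen‑type C‑acylation, the one‑flask equivalent of a Baker–Venkataraman sequence), and the third equivalent of base protects the product as its enolate.

Step 8
Reactants: 9 the β‑diketone
Product: 10 1‑[2‑hydroxy‑3‑iodo‑4‑(methoxymethoxy)‑6‑(allyloxy)phenyl]‑3‑[2,4‑bis(allyloxy)phenyl]‑2‑(3‑methylbut‑2‑en‑1‑yl)propane‑1,3‑dione (racemic, enolisable)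
Conditions: prenyl bromide (1.1 equiv), K2CO3 (1.1 equiv), acetone, rt
Reagents that add atoms: prenyl bromide (1‑bromo‑3‑methylbut‑2‑ene), CC(C)=CCBr
Why: The soft β‑diketone monoanion should be alkylated on its central carbon by the allylic bromide, while the phenol flanked by iodine and the chelating carbonyl is hindered.

Step 9
Reactants: 10 the 2‑prenyl β‑diketone
Product: 11 5‑(allyloxy)‑2‑[2,4‑bis(allyloxy)phenyl]‑7‑hydroxy‑8‑iodo‑3‑(3‑methylbut‑2‑en‑1‑yl)‑4H‑chromen‑4‑one
Conditions: HCl (cat., 3 M in MeOH), MeOH–THF, 50 °C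
Reagents that add atoms: none
Why: Acid‑catalysed cyclodehydration of the o‑hydroxyaryl β‑diketone closes the pyranone ring and the MOM acetal is methanolysed; only the hydroxyl next to iodine can cyclise because the other ortho oxygen carries an acid‑stable allyl group, so iodine must end at C8.

Step 10
Reactants: 11 the 7‑hydroxy‑8‑iodoflavone; 12 (E)‑2‑(2‑ethoxyethenyl)‑4,4,5,5‑tetramethyl‑1,3,2‑dioxaborolane
Product: 13 5‑(allyloxy)‑2‑[2,4‑bis(allyloxy)phenyl]‑8‑[(E)‑2‑ethoxyethenyl]‑7‑hydroxy‑3‑(3‑methylbut‑2‑en‑1‑yl)‑4H‑chromen‑4‑one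
Conditions: Pd(dppf)Cl2 (5 mol %), K3PO4, dioxane–H2O, 70 °C
Reagents that add atoms: none
Why: Suzuki–Miyaura coupling at the C8–I bond with retention of the E geometry; no allyl ether sits ortho to the C–Pd bond (O7 is free at this stage), so intramolecular Heck cyclisation is excluded, and any allyl scrambling between phenols is repaired in step 11.

Step 11
Reactants: 13 the 7‑hydroxy enol ether
Product: 15 2‑{5,7‑bis(allyloxy)‑2‑[2,4‑bis(allyloxy)phenyl]‑3‑(3‑methylbut‑2‑en‑1‑yl)‑4‑oxo‑4H‑chromen‑8‑yl}acetaldehyde, via enol ether 14 (not isolated)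
Conditions: allyl bromide, K2CO3, DMF, rt; then 2 M HCl, THF, rt
Reagents that add atoms: allyl bromide, C=CCBr; water, O
Why: Williamson allylation of the acidic 7‑OH first prevents benzofuran formation, then acid hydrolysis of the β‑aryl enol ether should give the arylacetaldehyde, which is used at once.

Step 12
Reactants: 16 methyl phenyl sulfone; 8 2,4‑bis(allyloxy)benzoyl chloride
Product: 17 1‑[2,4‑bis(allyloxy)phenyl]‑2‑(phenylsulfonyl)ethan‑1‑one
Conditions: 16 (2.2 equiv), n‑BuLi (2.1 equiv), THF, −78 °C; then 8, −78 → 0 °C; aq. NH4Cl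
Reagents that add atoms: none
Why: Claisen‑type acylation of the α‑sulfonyl carbanion; the second equivalent deprotonates the more acidic β‑keto sulfone and so prevents double acylation.

Step 13
Reactants: 17 the β‑keto sulfone; 6 2,4‑bis(allyloxy)benzaldehyde
Product: 18 (E)‑1,3‑bis[2,4‑bis(allyloxy)phenyl]‑2‑(phenylsulfonyl)prop‑2‑en‑1‑one
Conditions: piperidine (cat.), AcOH (cat.), toluene, reflux, Dean–Stark
Reagents that add atoms: none
Why: Knoevenagel condensation of the doubly activated methylene with the aldehyde; the isomer with aryl trans to the bulky sulfonyl group should predominate.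

Step 14
Reactants: 19 2‑bromopropene; 20 triphenylphosphine
Product: 21 triphenyl(prop‑1‑en‑2‑yl)phosphonium bromide
Conditions: Pd(PPh3)4 (2 mol %), toluene, 110 °C, sealed tube
Reagents that add atoms: none
Why: Oxidative addition of the alkenyl bromide to Pd(0) and C–P reductive elimination should give the alkenylphosphonium salt (Pd‑catalysed quaternisation of a triarylphosphine by an sp2 halide).

Step 15
Reactants: 15 the flavonylacetaldehyde; 18 the sulfonyl chalcone; 21 the isopropenylphosphonium salt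
Product: 24 8‑[(1R,6R)‑5‑[2,4‑bis(allyloxy)benzoyl]‑6‑[2,4‑bis(allyloxy)phenyl]‑3‑methyl‑5‑(phenylsulfonyl)cyclohex‑2‑en‑1‑yl]‑5,7‑bis(allyloxy)‑2‑[2,4‑bis(allyloxy)phenyl]‑3‑(3‑methylbut‑2‑en‑1‑yl)‑4H‑chromen‑4‑one (C5 epimers), via Michael adduct 22 (not isolated), via phosphonium ylide 23 (not isolated)
Conditions: (R)‑2‑[diphenyl(trimethylsilyloxy)methyl]pyrrolidine (20 mol %), PhCO2H (20 mol %), toluene, 0 °C → rt; then NaH (1.3 equiv), THF–DMF, 0 °C until H2 evolution stops; then 21 (1.5 equiv), 0 → 50 °C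
Reagents that add atoms: none
Why: The (R)‑diarylprolinol silyl ether converts 15 into its E‑enamine, whose α‑carbon (future C1) adds to the β‑carbon of 18 (future C6) from the face not shielded by the diphenyl(silyloxy)methyl group through the usual acyclic synclinal transition state, which should give the syn adduct 22 (2R,3R) resting as a cyclic hemiacetal without an acidic aldehyde α‑hydrogen; this is an enamine Michael addition of the kind known for aldehydes with β‑aryl nitroalkenes and geminally diactivated β‑aryl alkenes. NaH then removes the only strongly acidic proton, that of the α‑sulfonyl ketone (future C5); this carbanion adds to the CH2 terminus of the α‑methylvinylphosphonium salt (C4–C5 bond) to give ylide 23, which closes the ring by an intramolecular Wittig reaction on the formyl group (C2=C3 bond, 6‑exo‑trig attack of the ylide carbon), i.e. a vinylphosphonium Michael/Wittig annulation of the Schweizer type. C6 and C1 are set by the catalyst in the first bond formation and the syn relationship of the open chain becomes the trans C1/C6 relationship of the ring, while the quaternary C5 forms as a mixture that is immaterial because the sulfonyl group leaves in step 16. The required regiochemistry (aroyl on C5 next to C4H2, aryl on C6 next to C1) follows from the fixed polarity of the three components, and deprotonation at C5 in preference to the aldehyde α‑position is secured by the sulfonyl group (about five pKa units).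

Step 16
Reactants: 24 the cyclohexenyl sulfone
Product: 26 8‑[(1R,5S,6S)‑5‑[2,4‑bis(allyloxy)benzoyl]‑6‑[2,4‑bis(allyloxy)phenyl]‑3‑methylcyclohex‑2‑en‑1‑yl]‑5,7‑bis(allyloxy)‑2‑[2,4‑bis(allyloxy)phenyl]‑3‑(3‑methylbut‑2‑en‑1‑yl)‑4H‑chromen‑4‑one, via C5‑epimer mixture 25 (not isolated)
Conditions: SmI2 (2.5 equiv), THF–MeOH, −78 °C; aq. NH4Cl; then DBU (0.3 equiv), THF, rt
Reagents that add atoms: none
Why: Electron transfer to the aryl ketone and loss of benzenesulfinate (reductive cleavage of an α‑heteroatom‑substituted ketone) give the samarium enolate, which methanol protonates; DBU then equilibrates the epimerisable C5 to the all‑equatorial arrangement (aroyl trans to the C6 aryl, cis to the C1 flavonyl), which is 5S.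

Step 17
Reactants: 26 the octa‑O‑allyl ketone
Product: 27 8‑[(1R,5S,6S)‑5‑(2,4‑dihydroxybenzoyl)‑6‑(2,4‑dihydroxyphenyl)‑3‑methylcyclohex‑2‑en‑1‑yl]‑2‑(2,4‑dihydroxyphenyl)‑5,7‑dihydroxy‑3‑(3‑methylbut‑2‑en‑1‑yl)‑4H‑chromen‑4‑one (target)
Conditions: Pd(PPh3)4 (10 mol %), K2CO3, degassed MeOH–THF, 40 °C; aq. NH4Cl
Reagents that add atoms: none
Why: Pd(0) ionises each aryl allyl ether to a π‑allyl complex that methoxide captures (Tsuji–Trost‑type deallylation); these non‑acidic conditions should spare the prenyl group and the ring alkene, and C5 already holds its thermodynamic configuration.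

**Compound list**

1 | 2,4,6‑trihydroxyacetophenone | CC(=O)c1c(O)cc(O)cc1O | starting material
2 | 1‑[2,6‑dihydroxy‑4‑(methoxymethoxy)phenyl]ethan‑1‑one | CC(=O)c1c(O)cc(OCOC)cc1O | intermediate
3 | 1‑[2‑hydroxy‑4‑(methoxymethoxy)‑6‑(allyloxy)phenyl]ethan‑1‑one | CC(=O)c1c(O)cc(OCOC)cc1OCC=C | intermediate
4 | 1‑[2‑hydroxy‑3‑iodo‑4‑(methoxymethoxy)‑6‑(allyloxy)phenyl]ethan‑1‑one | CC(=O)c1c(O)c(I)c(OCOC)cc1OCC=C | intermediate
5 | 2,4‑dihydroxybenzaldehyde | O=Cc1ccc(O)cc1O | starting material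
6 | 2,4‑bis(allyloxy)benzaldehyde | O=Cc1ccc(OCC=C)cc1OCC=C | intermediate
7 | 2,4‑bis(allyloxy)benzoic acid | OC(=O)c1ccc(OCC=C)cc1OCC=C | intermediate
8 | 2,4‑bis(allyloxy)benzoyl chloride | ClC(=O)c1ccc(OCC=C)cc1OCC=C | intermediate
9 | 1‑[2‑hydroxy‑3‑iodo‑4‑(methoxymethoxy)‑6‑(allyloxy)phenyl]‑3‑[2,4‑bis(allyloxy)phenyl]propane‑1,3‑dione | O=C(CC(=O)c1ccc(OCC=C)cc1OCC=C)c1c(O)c(I)c(OCOC)cc1OCC=C | intermediate
10 | 2‑prenyl derivative of 9 (racemic, enolisable) | O=C(C(CC=C(C)C)C(=O)c1ccc(OCC=C)cc1OCC=C)c1c(O)c(I)c(OCOC)cc1OCC=C | intermediate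
11 | 5‑(allyloxy)‑2‑[2,4‑bis(allyloxy)phenyl]‑7‑hydroxy‑8‑iodo‑3‑prenyl‑4H‑chromen‑4‑one | CC(C)=CCc1c(-c2ccc(OCC=C)cc2OCC=C)oc2c(I)c(O)cc(OCC=C)c2c1=O | intermediate
12 | (E)‑2‑(2‑ethoxyethenyl)‑4,4,5,5‑tetramethyl‑1,3,2‑dioxaborolane | CCO/C=C/B1OC(C)(C)C(C)(C)O1 | starting material
13 | 5‑(allyloxy)‑2‑[2,4‑bis(allyloxy)phenyl]‑8‑[(E)‑2‑ethoxyethenyl]‑7‑hydroxy‑3‑prenyl‑4H‑chromen‑4‑one | CCO/C=C/c1c(O)cc(OCC=C)c2c(=O)c(CC=C(C)C)c(-c3ccc(OCC=C)cc3OCC=C)oc12 | intermediate
14 | 5,7‑bis(allyloxy)‑2‑[2,4‑bis(allyloxy)phenyl]‑8‑[(E)‑2‑ethoxyethenyl]‑3‑prenyl‑4H‑chromen‑4‑one | CCO/C=C/c1c(OCC=C)cc(OCC=C)c2c(=O)c(CC=C(C)C)c(-c3ccc(OCC=C)cc3OCC=C)oc12 | intermediate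
15 | 2‑{5,7‑bis(allyloxy)‑2‑[2,4‑bis(allyloxy)phenyl]‑3‑prenyl‑4‑oxo‑4H‑chromen‑8‑yl}acetaldehyde | O=CCc1c(OCC=C)cc(OCC=C)c2c(=O)c(CC=C(C)C)c(-c3ccc(OCC=C)cc3OCC=C)oc12 | intermediate
16 | methyl phenyl sulfone | CS(=O)(=O)c1ccccc1 | starting material
17 | 1‑[2,4‑bis(allyloxy)phenyl]‑2‑(phenylsulfonyl)ethan‑1‑one | O=C(CS(=O)(=O)c1ccccc1)c1ccc(OCC=C)cc1OCC=C | intermediate
18 | (E)‑1,3‑bis[2,4‑bis(allyloxy)phenyl]‑2‑(phenylsulfonyl)prop‑2‑en‑1‑one | O=S(=O)(c1ccccc1)/C(C(=O)c1ccc(OCC=C)cc1OCC=C)=C/c1ccc(OCC=C)cc1OCC=C | intermediate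
19 | 2‑bromopropene | CC(Br)=C | starting material
20 | triphenylphosphine | c1ccc(cc1)P(c1ccccc1)c1ccccc1 | starting material
21 | triphenyl(prop‑1‑en‑2‑yl)phosphonium bromide | C=C(C)[P+](c1ccccc1)(c1ccccc1)c1ccccc1.[Br-] | intermediate
22 | (2R,3R)‑3,5‑bis[2,4‑bis(allyloxy)phenyl]‑2‑flavonyl‑5‑oxo‑4‑(phenylsulfonyl)pentanal (C4 epimers; rests as cyclic hemiacetal) | O=C[C@@H](c1c(OCC=C)cc(OCC=C)c2c(=O)c(CC=C(C)C)c(-c3ccc(OCC=C)cc3OCC=C)oc12)[C@H](c1ccc(OCC=C)cc1OCC=C)C(S(=O)(=O)c1ccccc1)C(=O)c1ccc(OCC=C)cc1OCC=C | intermediate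
23 | (2R,3R)‑4‑[2,4‑bis(allyloxy)benzoyl]‑3‑[2,4‑bis(allyloxy)phenyl]‑2‑flavonyl‑4‑(phenylsulfonyl)‑6‑(triphenyl‑λ5‑phosphanylidene)heptanal (C4 epimers) | O=C[C@@H](c1c(OCC=C)cc(OCC=C)c2c(=O)c(CC=C(C)C)c(-c3ccc(OCC=C)cc3OCC=C)oc12)[C@H](c1ccc(OCC=C)cc1OCC=C)C(CC(C)=P(c1ccccc1)(c1ccccc1)c1ccccc1)(S(=O)(=O)c1ccccc1)C(=O)c1ccc(OCC=C)cc1OCC=C | intermediate
24 | (1R,6R)‑cyclohexenyl sulfone, C5 epimers (name in step 15) | CC(C)=CCc1c(-c2ccc(OCC=C)cc2OCC=C)oc2c([C@@H]3C=C(C)CC(S(=O)(=O)c4ccccc4)(C(=O)c4ccc(OCC=C)cc4OCC=C)[C@H]3c3ccc(OCC=C)cc3OCC=C)c(OCC=C)cc(OCC=C)c2c1=O | intermediate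
25 | desulfonylated ketone, (1R,6S), mixture of C5 epimers | CC(C)=CCc1c(-c2ccc(OCC=C)cc2OCC=C)oc2c([C@@H]3C=C(C)CC(C(=O)c4ccc(OCC=C)cc4OCC=C)[C@H]3c3ccc(OCC=C)cc3OCC=C)c(OCC=C)cc(OCC=C)c2c1=O | intermediate
26 | (1R,5S,6S) octa‑O‑allyl ketone (name in step 16) | CC(C)=CCc1c(-c2ccc(OCC=C)cc2OCC=C)oc2c([C@@H]3C=C(C)C[C@H](C(=O)c4ccc(OCC=C)cc4OCC=C)[C@H]3c3ccc(OCC=C)cc3OCC=C)c(OCC=C)cc(OCC=C)c2c1=O | intermediate
27 | 8‑[(1R,5S,6S)‑5‑(2,4‑dihydroxybenzoyl)‑6‑(2,4‑dihydroxyphenyl)‑3‑methylcyclohex‑2‑en‑1‑yl]‑2‑(2,4‑dihydroxyphenyl)‑5,7‑dihydroxy‑3‑(3‑methylbut‑2‑en‑1‑yl)‑4H‑chromen‑4‑one | CC(C)=CCc1c(-c2ccc(O)cc2O)oc2c([C@@H]3C=C(C)C[C@H](C(=O)c4ccc(O)cc4O)[C@H]3c3ccc(O)cc3O)c(O)cc(O)c2c1=O | target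

**Totals**

Total step count: 17. Longest linear sequence: 11 steps (1, 2, 3, 7, 8, 9, 10, 11, 15, 16, 17).

**Steps most likely to fail**

Step 15. The amine‑catalysed conjugate addition has to join two carbons that each carry an ortho,ortho′‑dioxygenated aryl group. It may stall, or proceed with poor facial or syn/anti selectivity, before the ring can be closed. Fallback, from 15 back to 24: 15 is condensed with (S)‑1‑amino‑2‑(methoxymethyl)pyrrolidine to give the SAMP hydrazone F1. LDA (THF, −78 °C) converts F1 into its azaenolate, a much stronger nucleophile than the catalytic enamine, which adds to 18 under auxiliary control to give the adduct hydrazone F2. The usual sense of attack on SAMP azaenolates corresponds to 2R here. The auxiliary is removed with saturated aqueous oxalic acid in a two‑phase system (ozone is excluded by the alkenes) to give aldehyde 22. This is closed with NaH and 21 as in the second half of step 15 and rejoins the route at 24.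

Step 8. O‑alkylation of the enolate oxygen or of the chelated phenoxide may compete with C‑alkylation of the β‑diketone. Fallback, from 4 back to 10: the phenoxide/enolate dianion of 4 (LiHMDS, 2.2 equiv, THF, −78 °C) is alkylated on carbon with prenyl bromide to give the α‑prenyl ketone F3. The dianion of F3 is then C‑acylated with 8 under the conditions of step 7, which gives 10 directly and removes the ambident diketone alkylation from the route.

Step 3. The iodination may lose regioselectivity (attack at C5 between the two ether groups instead of C3) or touch the allyl double bond. Fallback, from 2 back to 4: 2 is iodinated before the allyl group is introduced. Its two free ring positions are equivalent and no alkene is present, so only the monoiodide F4 can form. Mono‑allylation of F4 (allyl bromide 1 equiv, K2CO3, acetone) at the hydroxyl that is not flanked by iodine then gives 4.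

Further compounds
F1 | step 15 | SAMP hydrazone of aldehyde 15 | COC[C@@H]1CCCN1/N=C/Cc1c(OCC=C)cc(OCC=C)c2c(=O)c(CC=C(C)C)c(-c3ccc(OCC=C)cc3OCC=C)oc12
F2 | step 15 | SAMP hydrazone of Michael adduct 22 | COC[C@@H]1CCCN1/N=C/[C@@H](c1c(OCC=C)cc(OCC=C)c2c(=O)c(CC=C(C)C)c(-c3ccc(OCC=C)cc3OCC=C)oc12)[C@H](c1ccc(OCC=C)cc1OCC=C)C(S(=O)(=O)c1ccccc1)C(=O)c1ccc(OCC=C)cc1OCC=C
F3 | step 8 | 1‑[2‑hydroxy‑3‑iodo‑4‑(methoxymethoxy)‑6‑(allyloxy)phenyl]‑5‑methylhex‑4‑en‑1‑one | CC(C)=CCCC(=O)c1c(O)c(I)c(OCOC)cc1OCC=C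
F4 | step 3 | 1‑[2,6‑dihydroxy‑3‑iodo‑4‑(methoxymethoxy)phenyl]ethan‑1‑one | CC(=O)c1c(O)c(I)c(OCOC)cc1O
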